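**Retrosynthetic overview**
1. End game: the angelate goes last onto the equatorial 9-OH of a cis-8,9-diol. The axial 7β-isopropenyl/8α-OH pair comes from trans-diaxial cuprate opening of a 7α,8α-epoxide made from the 9α-allylic alcohol. The 4β-methyl comes from radical hydrogenation of a 4(15)-methylene.
2. Key disconnection: both rings of the trans-decalin are closed in one operation from an acyclic (2E,5Z)-trienal. An intramolecular ene reaction forms C5–C10 (ring B), then a carbonyl-ene reaction forms C2–C3 (ring A).
3. Enabling feature: ring A consists of two three-carbon units. C3–C4(C15)–C5 is the footprint of a 2,3-dimethylbut-2-enyl group used twice as ene donor (C5 = alkene carbon, C3 and C15 = its allylic methyls). C10–C1–C2 is the β-carbon-to-carbonyl span of an enal. The quaternary C5 lies on the fusion bond C5–C10 shared by rings A and B, and the (Z)-C7=C8 alkene of ring B pre-folds the chain.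
4. Stereochemistry: only C9 is set beforehand (CBS reduction). It relays to C5, C10 and C2 in the cascade, and the rigid decalin then controls C4, C7 and C8.
5. The cascade precursor is assembled from 2,3-dimethylbutadiene, ethynylmagnesium bromide and fumaraldehyde mono-dimethyl acetal.

Key step: step 9

Remark: eremophilane numbering is used for the cyclic compounds (C14 = methyl on C5, C15 = methyl on C4; α = face opposite the C5 methyl). 1-Bromo-2,3-dimethylbut-2-ene is assumed not to be stocked and is made in step 1.

**Step 1**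
Reactants: 1 2,3-dimethylbuta-1,3-diene
Product: 2 1-bromo-2,3-dimethylbut-2-ene
Conditions: HBr (33% in AcOH, 1.0 equiv), 0 °C → rt
Reagents that add atoms: hydrogen bromide, Br
Why: 1,4-hydrobromination of a 1,3-diene under thermodynamic control places bromide on the primary terminus and leaves the tetrasubstituted alkene that later serves as the double ene donor.

**Step 2**
Reactants: 2 1-bromo-2,3-dimethylbut-2-ene
Product: 3 4,5-dimethylhex-4-en-1-yne
Conditions: ethynylmagnesium bromide (1.5 equiv), CuCl (5 mol%), THF, 0 → 40 °C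
Reagents that add atoms: ethynylmagnesium bromide, C#C[Mg]Br
Why: copper-catalysed coupling of an alkynyl Grignard reagent with a primary allylic bromide, in which SN2 attack at the CH2 group should prevail over SN2' attack at the fully substituted alkene carbon.

**Step 3**
Reactants: 3 4,5-dimethylhex-4-en-1-yne; 4 (E)-4,4-dimethoxybut-2-enal
Product: 6 rac-(E)-1,1-dimethoxy-8,9-dimethyldeca-2,8-dien-5-yn-4-ol, via alkynylmagnesium bromide 5 (not isolated)
Conditions: EtMgBr (1.05 equiv), THF, 0 °C → rt; then 4, −20 → 0 °C; H2O
Reagents that add atoms: none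
Why: magnesiation of the terminal alkyne (the most acidic C–H) and 1,2-addition of the alkynyl Grignard reagent to the enal; the carbinol centre is racemic here and is set again in step 5.

**Step 4**
Reactants: 6 rac-(E)-1,1-dimethoxy-8,9-dimethyldeca-2,8-dien-5-yn-4-ol
Product: 7 (E)-1,1-dimethoxy-8,9-dimethyldeca-2,8-dien-5-yn-4-one
Conditions: MnO2 (15 equiv), CH2Cl2, rt
Reagents that add atoms: none
Why: MnO2 oxidation of a doubly activated (allylic and propargylic) alcohol under neutral conditions that should not isomerise the skipped enyne.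

**Step 5**
Reactants: 7 (E)-1,1-dimethoxy-8,9-dimethyldeca-2,8-dien-5-yn-4-one
Product: 8 (2E,4S)-1,1-dimethoxy-8,9-dimethyldeca-2,8-dien-5-yn-4-ol
Conditions: (S)-2-methyl-CBS-oxazaborolidine (20 mol%), catecholborane (1.5 equiv), CH2Cl2, −78 °C; then MeOH, H2O
Reagents that add atoms: none
Why: Corey–Bakshi–Shibata reduction in which the (E)-alkenyl group is the large and the unhindered alkynyl group the small substituent, so that the (S)-catalyst should deliver hydride to the face giving the (S)-carbinol (the future C9).

**Step 6**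
Reactants: 8 (2E,4S)-1,1-dimethoxy-8,9-dimethyldeca-2,8-dien-5-yn-4-ol
Product: 9 tert-butyl{[(2E,4S)-1,1-dimethoxy-8,9-dimethyldeca-2,8-dien-5-yn-4-yl]oxy}dimethylsilane
Conditions: TBSCl (1.3 equiv), imidazole (2.5 equiv), DMF, rt
Reagents that add atoms: tert-butyldimethylsilyl chloride, CC(C)(C)[Si](C)(C)Cl
Why: standard silylation; the bulky, weakly Lewis-basic silyl ether protects the carbinol during the Lewis acid step and acts there as the equatorial control element.

**Step 7**
Reactants: 9 tert-butyl{[(2E,4S)-1,1-dimethoxy-8,9-dimethyldeca-2,8-dien-5-yn-4-yl]oxy}dimethylsilane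
Product: 10 tert-butyl{[(2E,4R,5Z)-1,1-dimethoxy-8,9-dimethyldeca-2,5,8-trien-4-yl]oxy}dimethylsilane
Conditions: H2 (1 atm), Pd on CaCO3 poisoned with Pb(OAc)2 (Lindlar catalyst), quinoline, EtOAc, rt
Reagents that add atoms: none
Why: Lindlar semi-hydrogenation adds H2 syn to the alkyne only and gives the (Z)-alkene; the descriptor changes from S to R only because the CIP priorities change.

**Step 8**
Reactants: 10 tert-butyl{[(2E,4R,5Z)-1,1-dimethoxy-8,9-dimethyldeca-2,5,8-trien-4-yl]oxy}dimethylsilane
Product: 11 (2E,4R,5Z)-4-[(tert-butyldimethylsilyl)oxy]-8,9-dimethyldeca-2,5,8-trienal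
Conditions: PPTS (10 mol%), acetone/H2O (10:1), rt
Reagents that add atoms: water, O
Why: mild acid hydrolysis of an enal dimethyl acetal, which should be much faster than cleavage of the secondary silyl ether; the (E)-enal is the stable geometry.

**Step 9**
Reactants: 11 (2E,4R,5Z)-4-[(tert-butyldimethylsilyl)oxy]-8,9-dimethyldeca-2,5,8-trienal
Product: 13 trans-fused 8-(tert-butyldimethylsilyloxy)-4a-methyl-4-methylidene-octahydronaphthalen-2-ol (2α-OH; 5β-Me; 9α-OTBS; 10α-H), via monocyclic ene aldehyde 12 (not isolated)
Conditions: Me2AlCl (2.2 equiv), CH2Cl2 (0.02 M), −78 → −20 °C; aq potassium sodium tartrate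
Reagents that add atoms: none
Why: Proposed new method: the aluminium-complexed enal is attacked at its β-carbon C10 by C5 of the tetrasubstituted alkene and the developing cation at C4 is quenched by 1,5-hydrogen transfer from a C4 methyl to C1, an intramolecular ene reaction of a 1,7-diene that closes ring B (six-membered half-chair, 6-exo at the enal C=C) and releases the aluminium-bound aldehyde 12, whose carbonyl carbon C2 then adds to the CH2 terminus (C3) of the new isopropenyl group with hydrogen transfer from C15 to oxygen, a carbonyl-ene cyclization with the aldehyde tethered to the central carbon of the ene unit that closes ring A through a six-membered chair and leaves the 4(15)-methylene. The closest known reaction types are the Me2AlCl-mediated sequential ene annulation of simple alkenes with enals (intermolecular, same pair of bonds), Lewis-acid-promoted intramolecular ene cyclizations of 1,7-dienes with activated enophiles, and the carbonyl-ene route to 3-methylenecyclohexanols; new are their union in one acyclic substrate and the quaternary ring-fusion carbon formed from a tetrasubstituted ene donor. C10 and C5 should be controlled by the C9 silyl ether, which lies pseudo-equatorial and anti to the forming C5–C10 bond, and by A(1,3) strain, which keeps both reacting π-units equatorial and the C5 methyl axial, so that C4 and C1 end up trans (trans fusion, 5β-methyl, 10α-H). C2 should be controlled by the closed carbonyl-ene transition state, in which the oxygen can reach the C15 hydrogen only from an axial position, giving the 2α alcohol. The step needs attack at C5 and not C4 (six- against seven-membered ring), ene collapse of the zwitterion and not dihydropyran or cyclobutane formation (these side channels are reversible under the Lewis acid, whereas methane loss from the aluminium alkoxide makes the second ene step irreversible), and no reaction at the ring alkene, which is the least nucleophilic alkene and could only close a five-membered ring.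

**Step 10**
Reactants: 13 trans-fused 8-(tert-butyldimethylsilyloxy)-4a-methyl-4-methylidene-octahydronaphthalen-2-ol
Product: 14 trans-fused 8-(tert-butyldimethylsilyloxy)-4,4a-dimethyl-1,2,3,4,4a,5,8,8a-octahydronaphthalen-2-ol (2α-OH, 4β-Me, 5β-Me, 9α-OTBS, 10α-H, 7-ene)
Conditions: Mn(dpm)3 (10 mol%), PhSiH3 (1.5 equiv), t-BuOOH (1.5 equiv), i-PrOH, rt
Reagents that add atoms: none
Why: Mukaiyama-type hydrogen-atom-transfer hydrogenation, selective for the 1,1-disubstituted alkene (tertiary radical at C4) over the 1,2-disubstituted ring alkene; the C4 radical should take up hydrogen on its axial α-face, away from the adjacent axial C5 methyl, giving the equatorial and thermodynamically preferred 4β-methyl.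

**Step 11**
Reactants: 14 (2α-OH, 4β-Me, 5β-Me, 9α-OTBS octalinol)
Product: 15 2α-acetate of 14
Conditions: Ac2O (3 equiv), DMAP (10 mol%), pyridine, rt
Reagents that add atoms: acetic anhydride, CC(=O)OC(C)=O
Why: DMAP-catalysed acetylation of the only free hydroxyl; no stereocentre is touched.

**Step 12**
Reactants: 15 2α-acetate of 14
Product: 16 trans-fused 8-hydroxy-4,4a-dimethyl-1,2,3,4,4a,5,8,8a-octahydronaphthalen-2-yl acetate (2α-OAc, 9α-OH, 7-ene)
Conditions: HF·pyridine, pyridine, THF, 0 °C → rt
Reagents that add atoms: none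
Why: fluoride-driven Si–O cleavage under buffered conditions that leave the acetate and the allylic C–O bond intact.

**Step 13**
Reactants: 16 (2α-OAc, 9α-OH, 7-ene)
Product: 17 7α,8α-epoxide of 16 (2α-OAc, 9α-OH)
Conditions: VO(acac)2 (5 mol%), t-BuOOH (1.5 equiv), CH2Cl2, 0 °C → rt
Reagents that add atoms: tert-butyl hydroperoxide, CC(C)(C)OO
Why: hydroxyl-directed vanadium-catalysed epoxidation delivers oxygen syn to the 9α-hydroxyl, which is also the face away from the axial C5 methyl (matched), giving the 7α,8α-epoxide.

**Step 14**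
Reactants: 17 7α,8α-epoxide (2α-OAc, 9α-OH)
Product: 18 (2S,4S,5R,7R,8R,9S,10R)-8,9-dihydroxyeremophil-11-en-2-yl acetate (2α-OAc, 7β-isopropenyl, 8α-OH, 9α-OH)
Conditions: isopropenylmagnesium bromide (6 equiv), CuI (3 equiv), THF, −40 → 0 °C; aqueous work-up
Reagents that add atoms: isopropenylmagnesium bromide, C=C(C)[Mg]Br
Why: organocuprate epoxide opening under Fürst–Plattner control: the trans-fused ring can open only by the trans-diaxial path, i.e. attack at C7 from the β-face (also the carbon remote from the electron-withdrawing C9 oxygen), which sets the axial 7β-isopropenyl with inversion and the axial 8α-hydroxyl, while a cuprate should leave the acetate alone.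

**Step 15**
Reactants: 18 (2α-OAc, 7β-isopropenyl, 8α,9α-diol)
Product: 19 CNP0217919.1, (2S,4S,5R,7R,8R,9S,10R)-2-acetoxy-9-angeloyloxy-8-hydroxyeremophil-11-ene
Conditions: angelic acid (1.5 equiv), 2,4,6-trichlorobenzoyl chloride (1.5 equiv), Et3N (3 equiv), toluene, rt; then 18, 75 °C
Reagents that add atoms: angelic acid, C/C=C(/C)C(=O)O
Why: Yamaguchi-type mixed-anhydride esterification without nucleophilic catalyst, a protocol that transfers the angeloyl group without isomerisation to the tiglate; of the cis-diol the equatorial 9α-hydroxyl should be acylated in preference to the axial 8α-hydroxyl next to the axial isopropenyl group.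

**Compound list**
1 | 2,3-dimethylbuta-1,3-diene | C=C(C)C(C)=C | starting material
2 | 1-bromo-2,3-dimethylbut-2-ene | CC(C)=C(C)CBr | intermediate
3 | 4,5-dimethylhex-4-en-1-yne | C#CCC(C)=C(C)C | intermediate
4 | (E)-4,4-dimethoxybut-2-enal (fumaraldehyde mono-dimethyl acetal) | COC(OC)/C=C/C=O | starting material
5 | bromo(4,5-dimethylhex-4-en-1-yn-1-yl)magnesium | Br[Mg]C#CCC(C)=C(C)C | intermediate
6 | rac-(E)-1,1-dimethoxy-8,9-dimethyldeca-2,8-dien-5-yn-4-ol | COC(OC)/C=C/C(O)C#CCC(C)=C(C)C | intermediate
7 | (E)-1,1-dimethoxy-8,9-dimethyldeca-2,8-dien-5-yn-4-one | COC(OC)/C=C/C(=O)C#CCC(C)=C(C)C | intermediate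
8 | (2E,4S)-1,1-dimethoxy-8,9-dimethyldeca-2,8-dien-5-yn-4-ol | COC(OC)/C=C/[C@H](O)C#CCC(C)=C(C)C | intermediate
9 | tert-butyl{[(2E,4S)-1,1-dimethoxy-8,9-dimethyldeca-2,8-dien-5-yn-4-yl]oxy}dimethylsilane | COC(OC)/C=C/[C@H](O[Si](C)(C)C(C)(C)C)C#CCC(C)=C(C)C | intermediate
10 | tert-butyl{[(2E,4R,5Z)-1,1-dimethoxy-8,9-dimethyldeca-2,5,8-trien-4-yl]oxy}dimethylsilane | COC(OC)/C=C/[C@H](O[Si](C)(C)C(C)(C)C)/C=C\CC(C)=C(C)C | intermediate
11 | (2E,4R,5Z)-4-[(tert-butyldimethylsilyl)oxy]-8,9-dimethyldeca-2,5,8-trienal | O=C/C=C/[C@H](O[Si](C)(C)C(C)(C)C)/C=C\CC(C)=C(C)C | intermediate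
12 | 2-[2-(tert-butyldimethylsilyloxy)-6-methyl-6-(prop-1-en-2-yl)cyclohex-3-en-1-yl]acetaldehyde; silyloxy group, CH2CHO arm and isopropenyl group all equatorial (arm trans to both neighbours), ring methyl axial | C1[C@](C)(C(C)=C)[C@@H](CC=O)[C@H](O[Si](C)(C)C(C)(C)C)C=C1 | intermediate
13 | trans-fused 8-(tert-butyldimethylsilyloxy)-4a-methyl-4-methylidene-1,2,3,4,4a,5,8,8a-octahydronaphthalen-2-ol; 2α-OH (axial), 5β-Me, 9α-OTBS, 10α-H | C1[C@]2(C)C(=C)C[C@H](O)C[C@H]2[C@H](O[Si](C)(C)C(C)(C)C)C=C1 | intermediate
14 | trans-fused 8-(tert-butyldimethylsilyloxy)-4,4a-dimethyl-1,2,3,4,4a,5,8,8a-octahydronaphthalen-2-ol; 2α-OH, 4β-Me, 5β-Me, 9α-OTBS, 10α-H | C1[C@]2(C)[C@@H](C)C[C@H](O)C[C@H]2[C@H](O[Si](C)(C)C(C)(C)C)C=C1 | intermediate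
15 | 2α-acetate of 14 | C1[C@]2(C)[C@@H](C)C[C@H](OC(C)=O)C[C@H]2[C@H](O[Si](C)(C)C(C)(C)C)C=C1 | intermediate
16 | trans-fused 8-hydroxy-4,4a-dimethyl-1,2,3,4,4a,5,8,8a-octahydronaphthalen-2-yl acetate; 2α-OAc, 9α-OH, 7-ene | C1[C@]2(C)[C@@H](C)C[C@H](OC(C)=O)C[C@H]2[C@H](O)C=C1 | intermediate
17 | 7α,8α-epoxide of 16; 2α-OAc, 9α-OH | O1[C@@H]2C[C@]3(C)[C@@H](C)C[C@H](OC(C)=O)C[C@H]3[C@H](O)[C@H]12 | intermediate
18 | (2S,4S,5R,7R,8R,9S,10R)-8,9-dihydroxyeremophil-11-en-2-yl acetate; 2α-OAc, 7β-isopropenyl, 8α-OH, 9α-OH | C=C(C)[C@H]1C[C@]2(C)[C@@H](C)C[C@H](OC(C)=O)C[C@H]2[C@H](O)[C@@H]1O | intermediate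
19 | CNP0217919.1, (2S,4S,5R,7R,8R,9S,10R)-2-acetoxy-9-angeloyloxy-8-hydroxyeremophil-11-ene; 2α-OAc, 4β-Me, 5β-Me, 7β-isopropenyl, 8α-OH, 9α-OAng, 10α-H | C=C(C)[C@H]1C[C@]2(C)[C@@H](C)C[C@H](OC(C)=O)C[C@H]2[C@H](OC(=O)/C(C)=C\C)[C@@H]1O | target

**Step count**
Total steps: 15. Longest linear sequence: 15 steps (1 → 19).

**Steps most likely to fail**

1. Step 9 (proposed new method). The zwitterion formed on the first C–C bond formation may collapse along side channels, or ring A may close through the alternative transition state with poor facial control at C2. The fallback sets out from 11 and uncouples the two ring closures into separately precedented reactions. The first ene cyclization is run alone with a mild Lewis acid that does not promote the carbonyl-ene step (FeCl3 on alumina or ZnBr2, CH2Cl2), and aldehyde 12 is isolated. Ring A is then closed in a separate carbonyl-ene reaction (MeAlCl2, CH2Cl2, −78 °C), which returns to the route at 13. Should this closure give the equatorial alcohol, 2-epi-13 F1, it is hydrogenated as in step 10 to 2-epi-14 F2. Mitsunobu inversion of F2 with acetic acid (PPh3, DIAD, AcOH, THF) then gives the axial acetate and rejoins the route at 15.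

2. Step 14. Axial attack at C7 is syn to the axial C5 methyl and may be slow, so that attack of the organometallic on the acetate could compete. The fallback sets out from 14, before any ester is present. HF·pyridine should give the diol F3, and VO(acac)2/t-BuOOH the epoxy diol F4 (only the allylic 9-hydroxyl has an alkene to direct to). The epoxide is opened with excess isopropenylmagnesium bromide and catalytic CuI at up to room temperature to give the triol F5. The cis-8,9-diol is then converted into its dibutylstannylene acetal (Bu2SnO, toluene, reflux), which directs angeloylation (mixed anhydride as in step 15) to the equatorial O9 and gives the 9-angelate F6. Acetylation of the unhindered 2α-hydroxyl in preference to the flanked axial 8α-hydroxyl (Ac2O, pyridine, 0 °C) rejoins the route at 19.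

3. Step 15. Discrimination between the two hydroxyls may be incomplete under the forcing conditions angeloylation needs, and the Z double bond may isomerise. The fallback sets out from 18 and creates the Z-alkene after the acylation. Coupling with 2-[bis(2-methylphenoxy)phosphoryl]propanoic acid (DCC, DMAP cat., CH2Cl2, 0 °C), an unhindered acid that reacts at low temperature where the equatorial 9-hydroxyl is best distinguished, should give the phosphonate ester F7. A Z-selective Horner–Wadsworth–Emmons reaction of this diaryl phosphonate with acetaldehyde (NaI, DBU, THF, −78 → 0 °C) builds the angelate and rejoins the route at 19.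

**Further compounds**
F1 | step 9 | 2-epi-13 (2β-OH, equatorial) | C1[C@]2(C)C(=C)C[C@@H](O)C[C@H]2[C@H](O[Si](C)(C)C(C)(C)C)C=C1
F2 | step 9 | 2-epi-14 (2β-OH, 4β-Me) | C1[C@]2(C)[C@@H](C)C[C@@H](O)C[C@H]2[C@H](O[Si](C)(C)C(C)(C)C)C=C1
F3 | step 14 | trans-fused 4,4a-dimethyl-1,2,3,4,4a,5,8,8a-octahydronaphthalene-2,8-diol (2α-OH, 9α-OH, 7-ene) | C1[C@]2(C)[C@@H](C)C[C@H](O)C[C@H]2[C@H](O)C=C1
F4 | step 14 | 7α,8α-epoxide of F3 | O1[C@@H]2C[C@]3(C)[C@@H](C)C[C@H](O)C[C@H]3[C@H](O)[C@H]12
F5 | step 14 | (2S,4S,5R,7R,8R,9S,10R)-eremophil-11-ene-2,8,9-triol | C=C(C)[C@H]1C[C@]2(C)[C@@H](C)C[C@H](O)C[C@H]2[C@H](O)[C@@H]1O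
F6 | step 14 | 9-O-angeloyl derivative of F5 (2α-OH and 8α-OH free) | C=C(C)[C@H]1C[C@]2(C)[C@@H](C)C[C@H](O)C[C@H]2[C@H](OC(=O)/C(C)=C\C)[C@@H]1O
F7 | step 15 | 9-O-{2-[bis(2-methylphenoxy)phosphoryl]propanoyl} derivative of 18 (mixture at the phosphonate carbon) | C=C(C)[C@H]1C[C@]2(C)[C@@H](C)C[C@H](OC(C)=O)C[C@H]2[C@H](OC(=O)C(C)P(=O)(Oc3ccccc3C)Oc3ccccc3C)[C@@H]1O
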